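**Plan** (germacrane numbering: C1 furanone C=O, C2 furanone CH, C3 furanone O–C=, C4=C5 Z-olefin with C15H2OH on C4, C6 lactone O–CH, C7, C8 ester CH, C9, C10 quaternary O–C with C14 methyl, C11–C13 methylene lactone)
- Enabling feature: the furanone atoms O–C10–C1(=O)–C2=C3 are an isomer of the 4-hydroxy-2-ynone C10(OH)–C1≡C2–C3(=O). C3 lies between alkyne carbon C2 and vinyl carbon C4, so C3 can be carbon monoxide.
- Cuts: O–C3 first, then C2–C3 and C3–C4 (loss of CO). This opens the furanone and the ten-membered carbocycle together, leaving a monocyclic butyrolactone with a C4 vinyl iodide and a C10 tertiary propargylic alcohol. Further cuts are C7–C11 (epoxide opening) and C6–C7 (alkenylzinc plus enal).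
- Forward order: fragment A (C15, C4–C6) and fragment B (C7–C10, C14, C1, C2) are joined at C6–C7. The butyrolactone closes in step 14. The carbocycle and then the furanone close in one pot in step 17.
- Stereochemistry: C10 comes from a Sharpless epoxidation (L-(+)-tartrate) and C6 from a (−)-MIB-catalysed alkenylzinc addition. C7 and C8 come from a second, matched Sharpless epoxidation (D-(−)-tartrate) and an invertive 5-exo opening. The Z-C4=C5 geometry comes from trans-hydroalumination/iodination.
- Helpers: SiMe3 on C2 and O10 (off in step 11), Me2NH on C13 during the palladium step (off in step 18), and SiMe2tBu on O15 (off in step 19).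

Key step: step 17

Assumption: C11 in the phosphonate and amine-masked lactones (21, 24–28, F1–F4) is drawn as the thermodynamically favoured epimer, with its substituent trans to the C7 side chain. This centre is erased in steps 14 and 18 and has no bearing on the target.

Step 1
Reactants: 1 but-2-yne-1,4-diol
Product: 2 4-[(tert-butyldimethylsilyl)oxy]but-2-yn-1-ol
Conditions: NaH (1.0 equiv), THF, 0 °C; TBSCl (1.0 equiv), rt
Reagents that add atoms: tert-butyldimethylsilyl chloride, CC(C)(C)[Si](C)(C)Cl
Why: O-silylation of a symmetrical diol through its poorly soluble monosodium alkoxide should stop after one silyl transfer, and no stereocentre is formed.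

Step 2
Reactants: 2 4-[(tert-butyldimethylsilyl)oxy]but-2-yn-1-ol
Product: 4 (Z)-4-[(tert-butyldimethylsilyl)oxy]-3-iodobut-2-en-1-ol, via cyclic alanate 3 (not isolated)
Conditions: NaAlH2(OCH2CH2OMe)2 (1.1 equiv), THF, 0 °C to rt; then I2, −78 to 0 °C
Reagents that add atoms: iodine, II
Why: Hydroxyl-directed trans-hydroalumination of a propargylic alcohol places aluminium on the distal carbon C4 inside a five-membered alanate, and iodinolysis with retention should give only the Z-iodide with iodine (the later C3) cis to C6, which fixes the C4=C5 geometry of the target.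

Step 3
Reactants: 4 (Z)-4-[(tert-butyldimethylsilyl)oxy]-3-iodobut-2-en-1-ol
Product: 5 (Z)-4-[(tert-butyldimethylsilyl)oxy]-3-iodobut-2-enal (fragment A)
Conditions: MnO2, CH2Cl2, rt, dark
Reagents that add atoms: none
Why: MnO2 oxidation of an allylic alcohol is neutral and heterogeneous, so the silyl ether, the C–I bond and the Z geometry should survive.

Step 4
Reactants: 6 (E)-3-methylpent-2-en-4-yn-1-ol
Product: 8 (E)-3-methyl-5-(trimethylsilyl)pent-2-en-4-yn-1-ol, via bis-silyl enynol 7 (not isolated)
Conditions: nBuLi (2.2 equiv), THF, −78 °C; TMSCl (2.3 equiv), to rt; then 1 M HCl, rt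
Reagents that add atoms: trimethylsilyl chloride, C[Si](C)(C)Cl
Why: Double deprotonation, double silylation and selective acid hydrolysis of the labile O–Si bond is the standard C-silylation of an enynol, and the silyl group later tells the two alkynes of 13 apart.

Step 5
Reactants: 8 (E)-3-methyl-5-(trimethylsilyl)pent-2-en-4-yn-1-ol
Product: 9 {(2S,3S)-3-methyl-3-[(trimethylsilyl)ethynyl]oxiran-2-yl}methanol
Conditions: Ti(OiPr)4 (10 mol %), L-(+)-diethyl tartrate (12 mol %), tBuOOH, 4 Å sieves, CH2Cl2, −20 °C
Reagents that add atoms: tert-butyl hydroperoxide, CC(C)(C)OO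
Why: Sharpless asymmetric epoxidation of an E-trisubstituted allylic alcohol with the L-(+)-tartrate delivers oxygen to the face that gives the (2S,3S)-epoxide (the sense known for geraniol), the alkyne is inert, and the C10–O stereocentre is set here.

Step 6
Reactants: 9 {(2S,3S)-3-methyl-3-[(trimethylsilyl)ethynyl]oxiran-2-yl}methanol
Product: 10 (R)-3-methyl-5-(trimethylsilyl)pent-4-yne-1,3-diol
Conditions: NaAlH2(OCH2CH2OMe)2 (1.1 equiv), THF, −20 to 0 °C
Reagents that add atoms: none
Why: In the alkoxyaluminium hydride formed from a 2,3-epoxy alcohol the hydride is delivered intramolecularly to C9 and not to the tertiary C10, which gives the 1,3-diol with the C10–O bond and its configuration untouched, and one equivalent of reagent leaves no Al–H for hydroalumination of the alkyne.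

Step 7
Reactants: 10 (R)-3-methyl-5-(trimethylsilyl)pent-4-yne-1,3-diol
Product: 11 (R)-3-methyl-5-(trimethylsilyl)-1,3-bis[(trimethylsilyl)oxy]pent-4-yne
Conditions: TMSOTf (2.4 equiv), 2,6-lutidine, CH2Cl2, −78 to 0 °C
Reagents that add atoms: trimethylsilyl trifluoromethanesulfonate, C[Si](C)(C)OS(=O)(=O)C(F)(F)F
Why: Silyl triflate/lutidine silylation is strong enough for the tertiary propargylic alcohol and mild enough for the C-silyl alkyne.

Step 8
Reactants: 11 (R)-3-methyl-5-(trimethylsilyl)-1,3-bis[(trimethylsilyl)oxy]pent-4-yne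
Product: 12 (R)-3-methyl-5-(trimethylsilyl)-3-[(trimethylsilyl)oxy]pent-4-ynal
Conditions: (COCl)2, DMSO, CH2Cl2, −78 to −30 °C; Et3N, to 0 °C
Reagents that add atoms: none
Why: Under Swern conditions a primary trimethylsilyl ether is cleaved and oxidised in situ whereas the hindered tertiary one is not, so the C8 aldehyde should form without a separate deprotection.

Step 9
Reactants: 12 (R)-3-methyl-5-(trimethylsilyl)-3-[(trimethylsilyl)oxy]pent-4-ynal
Product: 13 (R)-3-methyl-1-(trimethylsilyl)-3-[(trimethylsilyl)oxy]hexa-1,5-diyne (fragment B)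
Conditions: Me3SiCHN2, lithium diisopropylamide, THF, −78 °C to rt
Reagents that add atoms: (trimethylsilyl)diazomethane, C[Si](C)(C)C=[N+]=[N-]
Why: The Colvin rearrangement (addition of the lithiated diazo compound, loss of silanolate and N2, 1,2-H shift of the alkylidene carbene) homologates the aldehyde to the terminal alkyne under aprotic conditions that keep the C–Si and O–Si bonds, and the new carbon is C7.

Step 10
Reactants: 13 (R)-3-methyl-1-(trimethylsilyl)-3-[(trimethylsilyl)oxy]hexa-1,5-diyne; 5 (Z)-4-[(tert-butyldimethylsilyl)oxy]-3-iodobut-2-enal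
Product: 16 (2Z,4S,5E,8R)-1-[(tert-butyldimethylsilyl)oxy]-2-iodo-8-methyl-10-(trimethylsilyl)-8-[(trimethylsilyl)oxy]deca-2,5-dien-9-yn-4-ol, via alkenylborane 14 (not isolated), via alkenylzinc 15 (not isolated)
Conditions: 13, Cy2BH, toluene, 0 °C to rt; Et2Zn, −78 °C; (−)-MIB [(2S)-3-exo-morpholinoisoborneol, 5 mol %], then 5, −20 to 0 °C
Reagents that add atoms: none
Why: Syn-hydroboration of the only terminal alkyne, boron-to-zinc exchange and amino-alcohol-catalysed 1,2-addition to the enal is the established catalytic asymmetric alkenylation of aldehydes, in which (−)-MIB directs attack to the Si face of 5 (the sense known for this ligand family with benzaldehyde) and so sets C6, while the E geometry of C7=C8 comes from the hydroboration.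

Step 11
Reactants: 16 (2Z,4S,5E,8R)-1-[(tert-butyldimethylsilyl)oxy]-2-iodo-8-methyl-10-(trimethylsilyl)-8-[(trimethylsilyl)oxy]deca-2,5-dien-9-yn-4-ol
Product: 17 (2Z,4S,5E,8R)-1-[(tert-butyldimethylsilyl)oxy]-2-iodo-8-methyldeca-2,5-dien-9-yne-4,8-diol
Conditions: K2CO3, MeOH, rt
Reagents that add atoms: none
Why: Base-catalysed methanolysis removes the alkynyl and the O-trimethylsilyl groups in one operation, while the tert-butyldimethylsilyl ether and the vinyl iodide are stable.

Step 12
Reactants: 17 (2Z,4S,5E,8R)-1-[(tert-butyldimethylsilyl)oxy]-2-iodo-8-methyldeca-2,5-dien-9-yne-4,8-diol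
Product: 18 (1R,2Z)-4-[(tert-butyldimethylsilyl)oxy]-1-{(2R,3R)-3-[(2R)-2-hydroxy-2-methylbut-3-yn-1-yl]oxiran-2-yl}-3-iodobut-2-en-1-ol
Conditions: Ti(OiPr)4 (20 mol %), D-(−)-diisopropyl tartrate (24 mol %), tBuOOH, 4 Å sieves, CH2Cl2, −20 °C
Reagents that add atoms: tert-butyl hydroperoxide, CC(C)(C)OO
Why: This is a matched Sharpless asymmetric epoxidation in which the D-(−)-tartrate makes the (4S)-alcohol the fast-reacting isomer and gives the anti (R,R)-epoxide at the E-C7=C8 bond, the Z-trisubstituted and iodine-deactivated C4=C5 bond reacts far more slowly, and any C6 epimer is left behind, so the C7–O and C8–O centres are set by the reagent.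

Step 13
Reactants: 18 (1R,2Z)-4-[(tert-butyldimethylsilyl)oxy]-1-{(2R,3R)-3-[(2R)-2-hydroxy-2-methylbut-3-yn-1-yl]oxiran-2-yl}-3-iodobut-2-en-1-ol; 19 diethylphosphonoacetic acid
Product: 20 O6-(diethylphosphonoacetate) of 18
Conditions: DCC, DMAP (cat.), CH2Cl2, 0 °C to rt
Reagents that add atoms: diethylphosphonoacetic acid (19), OC(=O)CP(=O)(OCC)OCC
Why: Steglich esterification acylates only the secondary allylic alcohol because the tertiary propargylic alcohol is too hindered, and it leaves the epoxide intact.

Step 14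
Reactants: 20 O6-(diethylphosphonoacetate) of 18
Product: 22 (4R,5S)-4-[(1R,3R)-1,3-dihydroxy-3-methylpent-4-yn-1-yl]-5-[(1Z)-3-[(tert-butyldimethylsilyl)oxy]-2-iodoprop-1-en-1-yl]-3-methylideneoxolan-2-one, via phosphono lactone 21 (not isolated)
Conditions: NaH (1.05 equiv), THF, 0 to 60 °C; then (CH2O)n, 0 °C to rt
Reagents that add atoms: formaldehyde (from paraformaldehyde), C=O
Why: The phosphonate-stabilised carbanion tethered through O6 opens the epoxide at C7 in a 5-exo-tet intramolecular alkylation (the same C2 regiochemistry as carbonate and urethane participation in 2,3-epoxy alcohols) with inversion at C7 and retention at C8, which turns the anti epoxy alcohol into the 6,7-trans lactone bearing the 8R carbinol, and the resulting phosphonate anion then undergoes Horner–Wadsworth–Emmons methylenation with formaldehyde.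

Step 15
Reactants: 22 (4R,5S)-4-[(1R,3R)-1,3-dihydroxy-3-methylpent-4-yn-1-yl]-5-[(1Z)-3-[(tert-butyldimethylsilyl)oxy]-2-iodoprop-1-en-1-yl]-3-methylideneoxolan-2-one
Product: 23 8-O-isobutyrate of 22
Conditions: (iPrCO)2O (1.2 equiv), DMAP (cat.), Et3N, CH2Cl2, 0 °C
Reagents that add atoms: isobutyric anhydride, CC(C)C(=O)OC(=O)C(C)C
Why: DMAP-catalysed acylation differentiates the secondary C8 alcohol from the tertiary propargylic C10 alcohol on steric grounds and does not touch any stereocentre.

Step 16
Reactants: 23 8-O-isobutyrate of 22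
Product: 24 (11R)-13-(dimethylamino)-11,13-dihydro derivative of 23 (seco precursor)
Conditions: Me2NH (2 M in THF), 0 °C; evaporation of excess amine
Reagents that add atoms: dimethylamine, CNC
Why: Aza-Michael addition of a secondary amine to an α-methylene-γ-butyrolactone is fast and reversible and gives the adduct with CH2NMe2 trans to the C7 side chain, and this temporary mask removes the acceptor alkene that would otherwise intercept the vinyl- or acylpalladium species of step 17.

Step 17
Reactants: 24 (11R)-13-(dimethylamino)-11,13-dihydro derivative of 23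
Product: 27 (6R,7R,8R,10R,11R)-13-(dimethylamino)-11,13-dihydro-15-O-(tert-butyldimethylsilyl) derivative of the target, via macrocyclic ynone 25 (not isolated), via enaminone 26 (not isolated)
Conditions: PdCl2(PPh3)2 (10 mol %), CuI (10 mol %), Et3N, CO (1 atm), THF, 24 added by syringe pump (final 1 mM), 25–40 °C; Ar purge, then Et2NH, rt; then AcOH–H2O, rt (one pot)
Reagents that add atoms: carbon monoxide, [C-]#[O+]; water, O
Why: Proposed new method: oxidative addition of zerovalent palladium into the C4–I bond (Z geometry retained) and fast CO insertion give a C3 acylpalladium iodide, the copper acetylide of C2 transmetalates, and reductive elimination from the eleven-membered acyl(alkynyl)palladacycle forms C2–C3 and closes the ten-membered carbocycle end to end as ynone 25; Et2NH then adds to the bent, strain-activated alkyne at C1 (the β-carbon of the C3 ketone) to give vinylogous amide 26, whose C10 hydroxyl attacks the C3 carbonyl in a transannular 5-exo-trig closure, and loss of water followed by hydrolysis of the C1 iminium ion gives the 3(2H)-furanone, so the step is a net CO insertion plus isomerisation. The closest known reaction types are the intermolecular carbonylative Sonogashira coupling of aryl or vinyl iodides with tertiary propargylic alcohols (whose 4-hydroxy-2-ynones are turned by amine and water into 3(2H)-furanones), the carbonylative Stille macrocyclisation, and palladium-mediated closures of ten-membered rings that hold alkynes, but their union in a ring-closing format has not been shown. No stereocentre is created, because C6, C7, C8 and C11 are spectators and C10 keeps its configuration since the C10–O bond is never broken (its oxygen becomes the ring oxygen, the oxygen of CO leaves as water, and the C1 oxygen comes from water). Carbonylative rather than direct coupling is secured by the substrate, because the CO-free product would be a nine-membered cyclic Z-enyne, and oligomerisation is held back by slow addition at high dilution. Heck or acylpalladation at C11=C13 is excluded by the Me2NH mask, amide formation by keeping the secondary amine out until CO has been purged, and ester formation by the silyl ether on O15 and the tertiary nature of O10. The regiochemistry of the hydration is fixed by the polarity of the ynone (attack at C1 only), and only O10 can reach C3 through a five-membered transition state.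

Step 18
Reactants: 27 (6R,7R,8R,10R,11R)-13-(dimethylamino)-11,13-dihydro-15-O-(tert-butyldimethylsilyl) derivative of the target
Product: 29 15-O-(tert-butyldimethylsilyl) ether of the target, via ammonium iodide 28 (not isolated)
Conditions: MeI, MeCN, rt; then aq. NaHCO3, EtOAc, rt
Reagents that add atoms: none
Why: Quaternisation followed by mild E1cB (Hofmann-type) elimination is the classical release of an α-methylene lactone from its amine adduct, it erases C11, and it touches no other centre.

Step 19
Reactants: 29 15-O-(tert-butyldimethylsilyl) ether of the target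
Product: 30 target, (4Z,6R,7R,8R,10R)-8-isobutyryloxy-15-hydroxy-1-oxo-3,10-epoxygermacra-2,4,11(13)-trien-12,6-olide
Conditions: HF·pyridine, pyridine, THF, 0 °C to rt
Reagents that add atoms: none
Why: Buffered fluoride-mediated desilylation of a primary allylic silyl ether is acidic and non-nucleophilic, so the methylene lactone, the furanone and the ester should survive.

**Compound list**
1 | but-2-yne-1,4-diol | OCC#CCO | starting material
2 | 4-[(tert-butyldimethylsilyl)oxy]but-2-yn-1-ol | OCC#CCO[Si](C)(C)C(C)(C)C | intermediate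
3 | sodium cyclic alkenylalanate (1,2-oxaluminole ate complex) | [Na+].COCCO[Al-]1(OCCOC)OCC=C1CO[Si](C)(C)C(C)(C)C | intermediate
4 | (Z)-4-[(tert-butyldimethylsilyl)oxy]-3-iodobut-2-en-1-ol | OC/C=C(/CO[Si](C)(C)C(C)(C)C)I | intermediate
5 | (Z)-4-[(tert-butyldimethylsilyl)oxy]-3-iodobut-2-enal | O=C/C=C(/CO[Si](C)(C)C(C)(C)C)I | intermediate
6 | (E)-3-methylpent-2-en-4-yn-1-ol | C#C/C(C)=C/CO | starting material
7 | (E)-3-methyl-5-(trimethylsilyl)-1-[(trimethylsilyl)oxy]pent-2-en-4-yne | C[Si](C)(C)C#C/C(C)=C/CO[Si](C)(C)C | intermediate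
8 | (E)-3-methyl-5-(trimethylsilyl)pent-2-en-4-yn-1-ol | C[Si](C)(C)C#C/C(C)=C/CO | intermediate
9 | {(2S,3S)-3-methyl-3-[(trimethylsilyl)ethynyl]oxiran-2-yl}methanol | C[Si](C)(C)C#C[C@]1(C)O[C@H]1CO | intermediate
10 | (R)-3-methyl-5-(trimethylsilyl)pent-4-yne-1,3-diol | C[Si](C)(C)C#C[C@@](C)(CCO)O | intermediate
11 | (R)-3-methyl-5-(trimethylsilyl)-1,3-bis[(trimethylsilyl)oxy]pent-4-yne | C[Si](C)(C)C#C[C@@](C)(CCO[Si](C)(C)C)O[Si](C)(C)C | intermediate
12 | (R)-3-methyl-5-(trimethylsilyl)-3-[(trimethylsilyl)oxy]pent-4-ynal | C[Si](C)(C)C#C[C@@](C)(CC=O)O[Si](C)(C)C | intermediate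
13 | (R)-3-methyl-1-(trimethylsilyl)-3-[(trimethylsilyl)oxy]hexa-1,5-diyne | C[Si](C)(C)C#C[C@@](C)(CC#C)O[Si](C)(C)C | intermediate
14 | (E)-alkenyl(dicyclohexyl)borane from 13 | C[Si](C)(C)C#C[C@@](C)(C/C=C/B(C1CCCCC1)C1CCCCC1)O[Si](C)(C)C | intermediate
15 | (E)-alkenyl(ethyl)zinc from 14 | C[Si](C)(C)C#C[C@@](C)(C/C=C/[Zn]CC)O[Si](C)(C)C | intermediate
16 | (2Z,4S,5E,8R)-1-[(tert-butyldimethylsilyl)oxy]-2-iodo-8-methyl-10-(trimethylsilyl)-8-[(trimethylsilyl)oxy]deca-2,5-dien-9-yn-4-ol | O[C@@H](/C=C/C[C@@](C)(O[Si](C)(C)C)C#C[Si](C)(C)C)/C=C(/CO[Si](C)(C)C(C)(C)C)I | intermediate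
17 | (2Z,4S,5E,8R)-1-[(tert-butyldimethylsilyl)oxy]-2-iodo-8-methyldeca-2,5-dien-9-yne-4,8-diol | O[C@@H](/C=C/C[C@@](C)(O)C#C)/C=C(/CO[Si](C)(C)C(C)(C)C)I | intermediate
18 | (1R,2Z)-4-[(tert-butyldimethylsilyl)oxy]-1-{(2R,3R)-3-[(2R)-2-hydroxy-2-methylbut-3-yn-1-yl]oxiran-2-yl}-3-iodobut-2-en-1-ol | O[C@@H]([C@H]1O[C@@H]1C[C@@](C)(O)C#C)/C=C(/CO[Si](C)(C)C(C)(C)C)I | intermediate
19 | diethylphosphonoacetic acid | OC(=O)CP(=O)(OCC)OCC | starting material
20 | O6-(diethylphosphonoacetate) of 18 | CCOP(=O)(OCC)CC(=O)O[C@@H]([C@H]1O[C@@H]1C[C@@](C)(O)C#C)/C=C(/CO[Si](C)(C)C(C)(C)C)I | intermediate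
21 | α-(diethoxyphosphoryl) lactone, 6,7-trans, phosphorus trans to the C7 chain, free 8R and 10R hydroxyls | CCOP(=O)(OCC)[C@@H]1C(=O)O[C@H](/C=C(/CO[Si](C)(C)C(C)(C)C)I)[C@H]1[C@H](O)C[C@@](C)(O)C#C | intermediate
22 | (4R,5S)-4-[(1R,3R)-1,3-dihydroxy-3-methylpent-4-yn-1-yl]-5-[(1Z)-3-[(tert-butyldimethylsilyl)oxy]-2-iodoprop-1-en-1-yl]-3-methylideneoxolan-2-one | C=C1C(=O)O[C@H](/C=C(/CO[Si](C)(C)C(C)(C)C)I)[C@H]1[C@H](O)C[C@@](C)(O)C#C | intermediate
23 | 8-O-isobutyrate of 22 | C=C1C(=O)O[C@H](/C=C(/CO[Si](C)(C)C(C)(C)C)I)[C@H]1[C@H](OC(=O)C(C)C)C[C@@](C)(O)C#C | intermediate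
24 | (11R)-13-(dimethylamino)-11,13-dihydro derivative of 23 | CN(C)C[C@@H]1C(=O)O[C@H](/C=C(/CO[Si](C)(C)C(C)(C)C)I)[C@H]1[C@H](OC(=O)C(C)C)C[C@@](C)(O)C#C | intermediate
25 | ten-membered 10-hydroxy-1-yn-3-one (C1≡C2, C3=O, 4Z), lactone and mask as in 24 | CN(C)C[C@@H]1C(=O)O[C@@H]2/C=C(/CO[Si](C)(C)C(C)(C)C)C(=O)C#C[C@](C)(O)C[C@@H](OC(=O)C(C)C)[C@@H]12 | intermediate
26 | ten-membered 1-(diethylamino)-1-en-3-one (vinylogous amide), C10 and C3 cis on C1=C2 | CN(C)C[C@@H]1C(=O)O[C@@H]2/C=C(/CO[Si](C)(C)C(C)(C)C)C(=O)/C=C(/N(CC)CC)[C@](C)(O)C[C@@H](OC(=O)C(C)C)[C@@H]12 | intermediate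
27 | (6R,7R,8R,10R,11R)-13-(dimethylamino)-11,13-dihydro-15-O-(tert-butyldimethylsilyl) derivative of the target | CN(C)C[C@@H]1C(=O)O[C@@H]2/C=C(/CO[Si](C)(C)C(C)(C)C)C3=CC(=O)[C@@](C)(C[C@@H](OC(=O)C(C)C)[C@@H]12)O3 | intermediate
28 | 13-(trimethylammonio) iodide of 27 | C[N+](C)(C)C[C@@H]1C(=O)O[C@@H]2/C=C(/CO[Si](C)(C)C(C)(C)C)C3=CC(=O)[C@@](C)(C[C@@H](OC(=O)C(C)C)[C@@H]12)O3.[I-] | intermediate
29 | 15-O-(tert-butyldimethylsilyl) ether of the target | C=C1C(=O)O[C@@H]2/C=C(/CO[Si](C)(C)C(C)(C)C)C3=CC(=O)[C@@](C)(C[C@@H](OC(=O)C(C)C)[C@@H]12)O3 | intermediate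
30 | (4Z,6R,7R,8R,10R)-8-isobutyryloxy-15-hydroxy-1-oxo-3,10-epoxygermacra-2,4,11(13)-trien-12,6-olide | C=C1C(=O)O[C@@H]2/C=C(/CO)C3=CC(=O)[C@@](C)(C[C@@H](OC(=O)C(C)C)[C@@H]12)O3 | target

**Step count and risks**

Total step count: 19. Longest linear sequence: 16 (steps 4–19, from 6). The other branch runs through steps 1–3 and joins at step 10.

Steps most likely to fail:

1. **Step 17.** The ring closure may lose out to intermolecular coupling, to capture of the long-lived acylpalladium species by adventitious nucleophiles, or to a reluctant reductive elimination in the strained palladacycle.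
   - The fallback installs C3 first and closes the ring by a Nozaki–Hiyama–Kishi reaction, a closure known for ten-membered rings that hold an alkyne. It sets out from 24.
   - Stille coupling with Bu3SnCH2OH (Pd(PPh3)4, dioxane, 80 °C) should give the hydroxymethyl seco-lactone F1, and MnO2 should give the C3 enal F2.
   - N-iodosuccinimide with AgNO3 (cat.) should give the iodoalkyne enal F3.
   - CrCl2 with NiCl2 (cat.) in THF at high dilution should give the macrocyclic propargylic alcohol F4. Both C3 epimers are usable.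
   - Dess–Martin oxidation returns to the route at 25, which is carried to 27 with Et2NH and then aqueous AcOH as in step 17.

2. **Step 14.** The soft carbanion may open the epoxide too slowly through the ester tether, so that phosphoryl transfer to O8 or acyl migration takes over.
   - The fallback reverses the polarity at C7 with a Barbier allylation and corrects C8 by inversion. It sets out from 5 and 12.
   - Divinylzinc with (−)-MIB (cat.) should add to 5 to give the vinyl carbinol F5.
   - Esterification with 2-(bromomethyl)acrylic acid (DCC, DMAP) should give the acrylate F6.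
   - Ring-closing metathesis with the second-generation Grubbs catalyst should give the bromomethyl butenolide F7.
   - Zn in THF/aq. NH4Cl with 12 should add through C7 anti to the C6 substituent. A closed chair transition state then gives the 8-epi alcohol F8.
   - Mitsunobu reaction with isobutyric acid (PPh3, DIAD) should invert C8 and give the bis-silyl isobutyrate F9.
   - AgNO3-catalysed protiodesilylation in aqueous acetone, followed by citric acid, returns to the route at 23.

3. **Step 6.** Hydroalumination of the newly formed propargylic alkoxide, or SN2′ attack on the alkynyl epoxide, may compete with hydride delivery to C9.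
   - The fallback avoids aluminium hydride altogether. It sets out from 9.
   - I2, PPh3 and imidazole should give the epoxy iodide F10.
   - Zn in refluxing EtOH should open it reductively to the tertiary allylic alcohol F11 without touching C10–O.
   - Hydroboration of the vinyl group with 9-BBN, followed by NaBO3·4H2O, returns to the route at 10.

**Further compounds**
F1 | step 17 | hydroxymethyl seco-lactone (iodine of 24 replaced by CH2OH) | CN(C)C[C@@H]1C(=O)O[C@H](/C=C(/CO[Si](C)(C)C(C)(C)C)CO)[C@H]1[C@H](OC(=O)C(C)C)C[C@@](C)(O)C#C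
F2 | step 17 | C3 enal | CN(C)C[C@@H]1C(=O)O[C@H](/C=C(/CO[Si](C)(C)C(C)(C)C)C=O)[C@H]1[C@H](OC(=O)C(C)C)C[C@@](C)(O)C#C
F3 | step 17 | iodoalkyne enal | CN(C)C[C@@H]1C(=O)O[C@H](/C=C(/CO[Si](C)(C)C(C)(C)C)C=O)[C@H]1[C@H](OC(=O)C(C)C)C[C@@](C)(O)C#CI
F4 | step 17 | macrocyclic propargylic alcohol (C3 epimers) | CN(C)C[C@@H]1C(=O)O[C@@H]2/C=C(/CO[Si](C)(C)C(C)(C)C)C(O)C#C[C@](C)(O)C[C@@H](OC(=O)C(C)C)[C@@H]12
F5 | step 14 | (3S,4Z)-6-[(tert-butyldimethylsilyl)oxy]-5-iodohexa-1,4-dien-3-ol | O[C@@H](C=C)/C=C(/CO[Si](C)(C)C(C)(C)C)I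
F6 | step 14 | 2-(bromomethyl)acrylate of F5 | C=C(CBr)C(=O)O[C@@H](C=C)/C=C(/CO[Si](C)(C)C(C)(C)C)I
F7 | step 14 | (5S)-3-(bromomethyl)-5-[(1Z)-3-[(tert-butyldimethylsilyl)oxy]-2-iodoprop-1-en-1-yl]furan-2(5H)-one | O=C1O[C@H](/C=C(/CO[Si](C)(C)C(C)(C)C)I)C=C1CBr
F8 | step 14 | 8-epi (8S) alcohol, 2-C- and 10-O-trimethylsilyl | C=C1C(=O)O[C@H](/C=C(/CO[Si](C)(C)C(C)(C)C)I)[C@H]1[C@@H](O)C[C@@](C)(O[Si](C)(C)C)C#C[Si](C)(C)C
F9 | step 14 | (8R)-isobutyrate, 2-C- and 10-O-trimethylsilyl | C=C1C(=O)O[C@H](/C=C(/CO[Si](C)(C)C(C)(C)C)I)[C@H]1[C@H](OC(=O)C(C)C)C[C@@](C)(O[Si](C)(C)C)C#C[Si](C)(C)C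
F10 | step 6 | epoxy iodide (CH2OH of 9 replaced by CH2I) | C[Si](C)(C)C#C[C@]1(C)O[C@H]1CI
F11 | step 6 | (R)-3-methyl-5-(trimethylsilyl)pent-1-en-4-yn-3-ol | C[Si](C)(C)C#C[C@@](C)(C=C)O
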